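Ring is what we want at 4.0 min, and it comes by a chain: the solid substrate dissolves to starting material, the activator turns that into activated form, and the activated form closes.

the same everywhere: solid substrate 0.0050 M

|  | activator | protic impurity | remark | time |
|---|---|---|---|---|
| dawn | 4.5 mM | 0.0075 mM | run made earlier |  |
| summer | 4.5 mM | 0.16 mM | run made earlier |  |
| south-east | 4.50 mM | 0.0120 mM |  | 4.0 min |
| north | 4.50 mM | 0.0250 mM |  | 4.0 min |
| east | 4.50 mM | 0.0500 mM |  | 4.0 min |
| north-east | 4.50 mM | 0.100 mM |  | 4.0 min |
| west | 4.50 mM | 0.200 mM |  | 4.0 min |

| run | time / min | ring / % | solid substrate / % |
|---|---|---|---|
| dawn | 0.250 | 1.0 | 92.4 |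
| dawn | 0.417 | 3.0 | 89.7 |
| dawn | 0.833 | 6.7 | 84.9 |
| dawn | 1.33 | 12.2 | 77.4 |
| dawn | 3.00 | 26.9 | 59.7 |
| summer | 0.500 | 2.8 | 87.1 |
| summer | 1.00 | 8.1 | 79.8 |
| summer | 1.50 | 13.0 | 73.0 |
| summer | 2.50 | 21.5 | 61.6 |
| summer | 3.00 | 26.1 | 57.5 |

(each reading ± 0.5 percentage points)

- in percentages every species weighs as the solid substrate in it: one open dimer counts as two
- as a solid, counted per litre of solution: solid substrate
- steps under discussion: starting material + activator -> activated form; activated form -> ring; starting material + activated form -> open dimer; solid substrate <-> starting material; starting material + protic impurity -> quenched substrate
- at the start none of the solid substrate is in solution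
- "hardly changes" means that all values lie within two and a half points (for a concentration: within two and a half percent of the largest)

1. amount of ring at the end, in percent of the solid substrate charged for south-east, north, east, north-east, west, in this order
2. the course of these numbers from the first flask to the last (falls all the way / falls, then rises / rises all the way / hardly changes / rises, then falls)

Take the main path by itself. The dawn run, with less impurity than the summer run, gained 15 percentage points of ring in the 1.67 min before its last reading, and a straight line from there reaches 35.7% at 4.0 min.

Now add the drain on the activator. By that last reading, the ring in the dawn run had used 29.9% of the activator's charge, so we expect the line to bend, and we read it as a high mark.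

The open dimer and the dissolved starting material come next. In the dawn run at 3.00 min, ring and solid together account for 86.6%; the remainder stands in other forms, and the slope we extended was read with it present.

Last comes the impurity, and here we write a balance. One impurity takes one starting material, and it is charged far below the solid, so it is the limiting reagent of that step. For west, its charge over the solid's charge is 4.00%, and this ratio is the toll: the share of the solid that the impurity can remove.

The earlier runs test it. The toll of the summer run exceeds that of the dawn run by 3.05%, and at 3.00 min ring plus solid read lower in summer by 3 points, each reading carrying 0.5 points. Charge and readings agree within that scatter, so we take the toll as paid by then.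

Yet ring differed by 0.8 points, so a reading of 0.262 of the toll reached the ring, a weak figure given that scatter. From south-east to west we therefore expect ring to fall about 0.99 points.

The forecast gives 34.6%, 34.5%, 34.4%, 34.2%, 33.8%, course hardly changes, holding that “the impurity simply eats a little substrate”. Its top value stands lower than our line, and its fall is 0.8 points.

    starting material + activator → activated form (k = 5.80 L mol⁻¹ s⁻¹)
    activated form → ring (k = 2.40 s⁻¹)
    starting material + activated form → open dimer (k = 560 L mol⁻¹ s⁻¹)
    solid substrate ⇌ starting material, rate k4*(cs4 - [starting material]) while solid is left; crystals form when [starting material] > cs4 (solubility = 0.570 mM, k = 0.0590 s⁻¹)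
    starting material + protic impurity → quenched substrate (k = 4300 L mol⁻¹ s⁻¹)

The flasks give 34.6%, 34.6%, 34.5%, 34.3%, 34.0%, course hardly changes, a fall of 0.6 points. Starting material at 4.00 min stands at 8.84% in south-east and 8.81% in west. The toll of 4.00% in west is paid in full, with 4.00% of quenched substrate and 0% of the impurity left at 4.00 min. North-east, with a toll of 2.00%, holds 2.00% of quenched substrate at 4.00 min.

The data were generated by integration on assumed constants; noise was put on by code.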